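The decalin is closed in one flask from an acyclic enone tetraester, exploiting the C3 oxygen and C19 carbonyl on quaternary C4, a malonate in disguise (labdane locants). An iron hydride adds H to C1 of the C1=C10 alkene; the tertiary C10 radical closes ring B by conjugate addition to C5 of the enone (C5–C10). Methoxide then closes ring A by Dieckmann condensation of the C2 ester enolate onto one C4 ester (C2–C3), which fixes C4 and leaves the other ester as the future C19 formyl group. One catalytically set carbinol centre, relayed to C9 by Claisen rearrangement, controls C10, C5 and C4. The C2 ester and C7 ketone are removed afterwards.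

Key step: step 8

Remark: locants C1–C20 are those of the labdane skeleton of the target (C3 bears the acetate, C4 the methyl C18 and the formyl carbon C19, C5 and C10 are the ring-fusion carbons, C8 carries the methyl C17, C9 the side chain C11–C16, C10 the methyl C20).

Step 1
Reactants: 1 methyl geranate, methyl (2E)-3,7-dimethylocta-2,6-dienoate
Product: 2 methyl (2E,6E)-3,7-dimethyl-8-oxoocta-2,6-dienoate
Conditions: SeO2, 95% EtOH, reflux
Reagents that add atoms: selenium dioxide, O=[Se]=O
Why: Riley allylic oxidation (ene reaction, then [2,3]-shift) attacks the (E)-methyl group of the electron-rich terminal alkene and leaves the conjugated enoate untouched, giving the (E)-enal that supplies C1, C9, C10, C20 and the whole side chain.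

Step 2
Reactants: 2 methyl (2E,6E)-3,7-dimethyl-8-oxoocta-2,6-dienoate; 3 1-methoxy-1-(trimethylsilyloxy)ethene
Product: 4 dimethyl (2E,6E,8R)-8-hydroxy-3,7-dimethyldeca-2,6-dienedioate
Conditions: Ti(OiPr)4, chiral binaphthyl Schiff-base ligand, 3,5-di-tert-butylsalicylic acid (3 mol % each), Et2O, 0 °C; 1 M HCl/THF work-up
Reagents that add atoms: none
Why: catalytic enantioselective Mukaiyama acetate aldol addition to the enal; the chiral tetravalent titanium Lewis acid (ligand antipode chosen for the 8R carbinol) sets the one stereocentre that is not relayed and adds C2 with its activating ester.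

Step 3
Reactants: 4 dimethyl (2E,6E,8R)-8-hydroxy-3,7-dimethyldeca-2,6-dienedioate; 5 allyl 2,2,2-trichloroacetimidate
Product: 6 dimethyl (2E,6E,8R)-3,7-dimethyl-8-(prop-2-en-1-yloxy)deca-2,6-dienedioate
Conditions: TfOH (5 mol %), cyclohexane/CH2Cl2, 0 °C
Reagents that add atoms: none
Why: acid-catalysed imidate O-allylation etherifies the base-sensitive β-hydroxy ester without retro-aldol cleavage and without touching the stereocentre.

Step 4
Reactants: 6 dimethyl (2E,6E,8R)-3,7-dimethyl-8-(prop-2-en-1-yloxy)deca-2,6-dienedioate
Product: 8 dimethyl (2E,6R,7E)-3,7-dimethyl-6-[(2R)-1-oxopropan-2-yl]deca-2,7-dienedioate, via propenyl ether 7 (not isolated)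
Conditions: [IrCl(cyclooctene)2]2 (1 mol %), PCy3, NaBPh4, CH2Cl2/acetone, rt; then PPh3, ClCH2CH2Cl, 80 °C
Reagents that add atoms: none
Why: iridium-hydride isomerization of the allyl ether to the (E)-propenyl ether, then Claisen rearrangement through a chair transition state with the CH2CO2Me group equatorial; this forms C8–C9, transfers the carbinol chirality to C9, sets C8 and gives the (E)-C1=C10 alkene and the C7 aldehyde.

Step 5
Reactants: 9 dimethyl 2-methylpropanedioate; 10 1-[(trimethylsilyl)ethynyl]-1,2-benziodoxol-3(1H)-one
Product: 11 dimethyl 2-ethynyl-2-methylpropanedioate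
Conditions: Bu4NF, THF, −78 °C to rt; aqueous NH4Cl work-up
Reagents that add atoms: none
Why: electrophilic α-ethynylation of the stabilized enolate by the ethynyl benziodoxolone released in situ by fluoride; it builds the quaternary C4 with both ester groups (C3, C19), the methyl C18 and the C5–C6 unit.

Step 6
Reactants: 8 dimethyl (2E,6R,7E)-3,7-dimethyl-6-[(2R)-1-oxopropan-2-yl]deca-2,7-dienedioate; 11 dimethyl 2-ethynyl-2-methylpropanedioate
Product: 12 allylic alcohol joining the two fragments through an (E)-C5=C6 alkene (C7 carbinol as both epimers)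
Conditions: 11, Cp2Zr(H)Cl, CH2Cl2, rt; Me2Zn, −65 °C; then 8, 0 °C; aqueous NH4Cl work-up
Reagents that add atoms: none
Why: syn hydrozirconation of the terminal alkyne, transmetalation to zinc and 1,2-addition of the (E)-alkenylzinc to the aldehyde form C6–C7 without touching the four ester groups; the new carbinol centre is removed in the next step.

Step 7
Reactants: 12 allylic alcohol
Product: 13 acyclic enone tetraester (cyclization precursor)
Conditions: Dess–Martin periodinane, NaHCO3, CH2Cl2, rt
Reagents that add atoms: none
Why: mild Dess–Martin oxidation of the allylic alcohol gives the (E)-enone acceptor without epimerizing C8 or C9.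

Step 8
Reactants: 13 acyclic enone tetraester
Product: 15 trans-decalin 3,7-diketone with methyl esters at C2 + C19 (axial) + C15, via ring-B keto tetraester 14 (not isolated)
Conditions: Fe(acac)3 (30 mol %), PhSiH3, MeOH/ethylene glycol, 60 °C, high dilution; then NaOMe, MeOH, 60 °C; aqueous HCl work-up
Reagents that add atoms: none
Why: The iron hydride formed from Fe(acac)3 and PhSiH3 transfers a hydrogen atom to C1 of the trisubstituted C1=C10 alkene, the tertiary C10 radical adds 6-endo-trig to C5 of the enone (Giese addition, ring B), and the α-keto radical is reduced and protonated to give 14. Methoxide then deprotonates C2, which attacks one of the two ester groups on C4 (6-exo-trig acyl substitution, ring A), and the enolate of the β-keto ester 15 is the thermodynamic sink. The closest known reaction types are the metal-hydride hydrogen-atom-transfer reductive olefin–enone coupling in its intramolecular form and the Dieckmann condensation. Ring B should close through a chair-like transition state with the C8 methyl, the C9 side chain and the C4 group on C5 equatorial and with the longer C10 chain in the less crowded equatorial site next to H9, so that the C10 methyl becomes axial and C5–H is trans to it; C9 is the controlling centre. Ring A should close through the chair in which the unreacted ester on C4 is axial (cis to the C10 methyl) and the C4 methyl equatorial, because the alternative places two methyl groups 1,3-diaxial; this reversible step desymmetrizes C4. The step needs hydrogen-atom transfer to the unconjugated alkene in preference to the two conjugated ones and six-ring closure onto the enone in preference to five-ring closure onto the β,β-disubstituted side-chain enoate, which the higher reactivity of the isolated alkene towards the hydride and of the β-monosubstituted enone towards the nucleophilic radical should secure.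

Step 9
Reactants: 15 trans-decalin 3,7-diketone triester
Product: 16 7-hydroxy β-keto ester (C7 hydroxyl axial)
Conditions: NaH, THF, 0 °C; then LiBH(s-Bu)3, −78 °C; aqueous NH4Cl work-up
Reagents that add atoms: none
Why: the β-keto ester is masked as its sodium enolate, so the bulky hydride reduces only the C7 ketone (chemoselective hydride reduction), from the equatorial side, and gives the axial alcohol needed for anti elimination.

Step 10
Reactants: 16 7-hydroxy β-keto ester
Product: 18 7-hydroxy-3-oxo acid (C15 acid + C19 methyl ester), via β-keto diacid 17 (not isolated)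
Conditions: LiOH, THF/MeOH/H2O, rt; then 1 M HCl, 50 °C
Reagents that add atoms: lithium hydroxide, [Li+].[OH-]
Why: saponification of the two unhindered methyl esters (the neopentyl axial C19 ester resists) and decarboxylation of the β-keto acid remove the C2 activating group and free the side-chain acid.

Step 11
Reactants: 18 7-hydroxy-3-oxo acid
Product: 19 3-oxo-Δ7 acid with C19 methyl ester
Conditions: POCl3, pyridine, 0 to 50 °C; then aqueous NaHCO3, acidify
Reagents that add atoms: none
Why: E2 dehydration of the axial C7 dichlorophosphate with the antiperiplanar axial H8 should favour the more substituted (Zaitsev) C7=C8 alkene; the C3 ketone and the hindered ester are inert.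

Step 12
Reactants: 19 3-oxo-Δ7 acid with C19 methyl ester
Product: 21 3-hydroxy-19-hydroxymethyl acid, via hydroxy ester 20 (not isolated)
Conditions: LiBH(s-Bu)3, THF, −78 °C; then LiBHEt3, 0 °C to rt; aqueous NH4Cl
Reagents that add atoms: none
Why: the bulky hydride attacks the C3 ketone from the equatorial side and sets the axial 3S alcohol; the small, strongly nucleophilic hydride then reduces the hindered C19 ester while the lithium carboxylate of the side chain is not reduced (two successive hydride reductions).

Step 13
Reactants: 21 3-hydroxy-19-hydroxymethyl acid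
Product: 22 3-hydroxy-19-oxo acid
Conditions: TEMPO (10 mol %), PhI(OAc)2, CH2Cl2, rt
Reagents that add atoms: none
Why: oxoammonium (TEMPO) oxidation is selective for the primary neopentyl alcohol over the hindered axial secondary alcohol and stops at the aldehyde.

Step 14
Reactants: 22 3-hydroxy-19-oxo acid
Product: 23 target, CNP0312710.1
Conditions: Ac2O, pyridine, DMAP (cat.), 40 °C; aqueous work-up
Reagents that add atoms: acetic anhydride, CC(=O)OC(C)=O
Why: DMAP-catalysed acylation of the axial C3 alcohol; the carboxylic acid is recovered as such after the aqueous work-up, and the quaternary C4 prevents β-elimination of the acetate.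

Compound list

1 | methyl geranate, methyl (2E)-3,7-dimethylocta-2,6-dienoate | CC(C)=CCC/C(C)=C/C(=O)OC | starting material
2 | methyl (2E,6E)-3,7-dimethyl-8-oxoocta-2,6-dienoate | O=C/C(C)=C/CC/C(C)=C/C(=O)OC | intermediate
3 | 1-methoxy-1-(trimethylsilyloxy)ethene | C=C(OC)O[Si](C)(C)C | starting material
4 | dimethyl (2E,6E,8R)-8-hydroxy-3,7-dimethyldeca-2,6-dienedioate | COC(=O)C[C@@H](O)/C(C)=C/CC/C(C)=C/C(=O)OC | intermediate
5 | allyl 2,2,2-trichloroacetimidate | C=CCOC(=N)C(Cl)(Cl)Cl | starting material
6 | dimethyl (2E,6E,8R)-3,7-dimethyl-8-(prop-2-en-1-yloxy)deca-2,6-dienedioate | COC(=O)C[C@@H](OCC=C)/C(C)=C/CC/C(C)=C/C(=O)OC | intermediate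
7 | dimethyl (2E,6E,8R)-3,7-dimethyl-8-[(1E)-prop-1-en-1-yloxy]deca-2,6-dienedioate | COC(=O)C[C@@H](O/C=C/C)/C(C)=C/CC/C(C)=C/C(=O)OC | intermediate
8 | dimethyl (2E,6R,7E)-3,7-dimethyl-6-[(2R)-1-oxopropan-2-yl]deca-2,7-dienedioate | O=C[C@H](C)[C@@H](CC/C(C)=C/C(=O)OC)/C(C)=C/CC(=O)OC | intermediate
9 | dimethyl 2-methylpropanedioate | COC(=O)C(C)C(=O)OC | starting material
10 | 1-[(trimethylsilyl)ethynyl]-1,2-benziodoxol-3(1H)-one | C[Si](C)(C)C#CI1OC(=O)c2ccccc12 | starting material
11 | dimethyl 2-ethynyl-2-methylpropanedioate | C#CC(C)(C(=O)OC)C(=O)OC | intermediate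
12 | dimethyl 2-[(1E,4R,5R,6E)-3-hydroxy-9-methoxy-5-[(3E)-5-methoxy-3-methyl-5-oxopent-3-en-1-yl]-4,6-dimethyl-9-oxonona-1,6-dien-1-yl]-2-methylpropanedioate, both C7 carbinol epimers | COC(=O)C(C)(C(=O)OC)/C=C/C(O)[C@H](C)[C@@H](CC/C(C)=C/C(=O)OC)/C(C)=C/CC(=O)OC | intermediate
13 | dimethyl 2-[(1E,4R,5R,6E)-9-methoxy-5-[(3E)-5-methoxy-3-methyl-5-oxopent-3-en-1-yl]-4,6-dimethyl-3,9-dioxonona-1,6-dien-1-yl]-2-methylpropanedioate | COC(=O)C(C)(C(=O)OC)/C=C/C(=O)[C@H](C)[C@@H](CC/C(C)=C/C(=O)OC)/C(C)=C/CC(=O)OC | intermediate
14 | ring-B ketone: cyclohexanone (C7 oxo) with C(CH3)(CO2Me)2 at C5, CH3 (axial) and CH2CH2CO2Me at C10, the (E)-CH2CH2C(CH3)=CHCO2Me chain at C9 and CH3 at C8, all but the C10 methyl equatorial | O=C1C[C@H](C(C)(C(=O)OC)C(=O)OC)[C@@](C)(CCC(=O)OC)[C@H](CC/C(C)=C/C(=O)OC)[C@H]1C | intermediate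
15 | trans-decalin 3,7-diketone: CO2Me at C2 (enolizable), CH3 (equatorial) and CO2Me (axial, C19) at C4, CH3 at C8, side chain (E)-CH2CH2C(CH3)=CHCO2Me at C9, axial CH3 at C10 | O=C1C(C(=O)OC)C[C@@]2(C)[C@H](CC/C(C)=C/C(=O)OC)[C@@H](C)C(=O)C[C@@H]2[C@]1(C)C(=O)OC | intermediate
16 | 7-hydroxy β-keto ester: as 15 with an axial hydroxyl at C7 in place of the ketone | O=C1C(C(=O)OC)C[C@@]2(C)[C@H](CC/C(C)=C/C(=O)OC)[C@@H](C)[C@@H](O)C[C@@H]2[C@]1(C)C(=O)OC | intermediate
17 | β-keto diacid: as 16 with CO2H at C2 and at C15, C19 methyl ester kept | O=C1C(C(=O)O)C[C@@]2(C)[C@H](CC/C(C)=C/C(=O)O)[C@@H](C)[C@@H](O)C[C@@H]2[C@]1(C)C(=O)OC | intermediate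
18 | 7-hydroxy-3-oxo acid: C2 unsubstituted, C15 acid, C19 methyl ester | O=C1CC[C@@]2(C)[C@H](CC/C(C)=C/C(=O)O)[C@@H](C)[C@@H](O)C[C@@H]2[C@]1(C)C(=O)OC | intermediate
19 | 3-oxo-Δ7 acid: C7=C8 alkene, C15 acid, C19 methyl ester | O=C1CC[C@@]2(C)[C@H](CC/C(C)=C/C(=O)O)C(C)=CC[C@@H]2[C@]1(C)C(=O)OC | intermediate
20 | 3-hydroxy ester: axial (3S) hydroxyl, C19 methyl ester, C15 acid | O[C@H]1CC[C@@]2(C)[C@H](CC/C(C)=C/C(=O)O)C(C)=CC[C@@H]2[C@]1(C)C(=O)OC | intermediate
21 | 3-hydroxy-19-hydroxymethyl acid | O[C@H]1CC[C@@]2(C)[C@H](CC/C(C)=C/C(=O)O)C(C)=CC[C@@H]2[C@]1(C)CO | intermediate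
22 | 3-hydroxy-19-oxo acid | O[C@H]1CC[C@@]2(C)[C@H](CC/C(C)=C/C(=O)O)C(C)=CC[C@@H]2[C@]1(C)C=O | intermediate
23 | CNP0312710.1, the 3-acetoxy-19-oxo-labda-7,13E-dien-15-oic acid of configuration 3S,4S,5S,9R,10S | CC(=O)O[C@H]1CC[C@@]2(C)[C@H](CC/C(C)=C/C(=O)O)C(C)=CC[C@@H]2[C@]1(C)C=O | target

Total step count: 14. Longest linear sequence: 13 steps (steps 1–4 and 6–14, from methyl geranate).

Steps most likely to fail

Step 8. The C10 radical is planar and its two free substituents (methyl and the C1 chain) differ little in size, so facial selectivity at C10 may be poor; the wrong face leads to the cis-fused decalin after ring-A closure. The radical may also close a five-membered ring onto the side-chain enoate, the enone may be reduced before it is attacked, and methoxide may select the wrong C4 ester or scramble the side-chain alkene geometry through its dienolate. The fallback sets out from 13 and replaces the radical by an anionic, reversible C–C bond formation. Catalytic KOt-Bu in t-BuOH/THF at 0 °C should form the dienolate of the β,γ-unsaturated ester, whose γ-carbon (C10) adds to C5 of the enone in an intramolecular vinylogous Michael reaction and gives the ring-B keto acrylate F1, in which C10 carries an (E)-CH=CH–CO2Me group; because this addition can revert, the more stable ring-B diastereomer can accumulate. Conjugate reduction of the acrylate of F1 with [(Ph3P)CuH]6 and PhSiH3 in toluene should give 14, and NaOMe in MeOH then closes ring A by Dieckmann condensation, so that the route is rejoined at 15.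

Step 11. Elimination towards C6 instead of C8, or cationic rearrangement, would give the wrong alkene. The fallback sets out from 15 and fixes the alkene position through an enolate. NaH masks the β-keto ester, slightly less than one equivalent of KHMDS at 0 °C lets the C7 ketone equilibrate to the more substituted enolate, and PhNTf2 traps it as the C7=C8 enol triflate F2 (aqueous NH4Cl work-up). Pd(OAc)2, PPh3, HCO2H and Bu3N in DMF should reduce the triflate to the Δ7 β-keto ester F3. LiOH hydrolyses F3 to the Δ7 β-keto diacid F4, which loses CO2 in warm dilute HCl as in step 10, and the route is rejoined at 19.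

Step 6. Transmetalation and addition of the hindered alkenyl group, which carries two chelating ester groups, may be slow, so that methyl transfer from zinc or epimerization of the α-centre (C8) of the aldehyde competes. The fallback sets out from 11 and 8 and replaces the zinc reagent by a chromium reagent made from a halide. Hydrozirconation of 11 with Cp2Zr(H)Cl in CH2Cl2 and quenching with I2 should give the (E)-alkenyl iodide F5. CrCl2 with catalytic NiCl2 in DMSO at rt (Nozaki–Hiyama–Kishi coupling, aqueous NH4Cl work-up) should add F5 to the aldehyde of 8 without base and without touching the esters, and the route is rejoined at 12.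

Further compounds

F1 | step 8 | ring-B keto acrylate: as 14 but with an (E)-CH=CH–CO2Me group on C10 in place of CH2CH2CO2Me | O=C1C[C@H](C(C)(C(=O)OC)C(=O)OC)[C@@](C)(/C=C/C(=O)OC)[C@H](CC/C(C)=C/C(=O)OC)[C@H]1C
F2 | step 11 | C7=C8 enol triflate of 15 (triflate on C7) | O=C1C(C(=O)OC)C[C@@]2(C)[C@H](CC/C(C)=C/C(=O)OC)C(C)=C(OS(=O)(=O)C(F)(F)F)C[C@@H]2[C@]1(C)C(=O)OC
F3 | step 11 | Δ7 β-keto ester: as 15 with a C7=C8 alkene in place of the C7 ketone | O=C1C(C(=O)OC)C[C@@]2(C)[C@H](CC/C(C)=C/C(=O)OC)C(C)=CC[C@@H]2[C@]1(C)C(=O)OC
F4 | step 11 | Δ7 β-keto diacid: as F3 with CO2H at C2 and at C15, C19 methyl ester kept | O=C1C(C(=O)O)C[C@@]2(C)[C@H](CC/C(C)=C/C(=O)O)C(C)=CC[C@@H]2[C@]1(C)C(=O)OC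
F5 | step 6 | dimethyl 2-[(E)-2-iodoethenyl]-2-methylpropanedioate | COC(=O)C(C)(/C=C/I)C(=O)OC
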